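The cyclohexene ring B (C5–C10, labdane numbering) is cut at C5–C10 and C8–C9. A C5=C6–C7=C8 silyloxy diene and the (E)-C9=C10 enoate, tethered through C1–C4, then close rings A and B in one thermal intramolecular Diels–Alder reaction, which also sets C9 and C10 under the direction of the C3 silyloxy centre. The precursor is an acyclic triene built from (S)-pantolactone that carries the C2 dioxolane, the C3 silyl ether and the C4 gem-dimethyl group. The C6 enol ether of the adduct then serves ring-fusion equilibration at C5, introduction of the C7=C8 alkene and removal of the C6 oxygen. The C11 ester is finally extended by B-alkyl Suzuki coupling.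

Key step: step 13

Remark (numbering): labdane locants are used throughout: C1–C10 for the decalin, C11–C16 for the side chain, C17 on C8, C18/C19 on C4, C20 on C10.
Remark (assumption): the cycloadduct is formulated as the ester-endo, trans-fused diastereomer; an ester-exo, cis-fused adduct would have the same C3, C9 and C10 configuration and would converge at the 7-en-6-one.
Remark (ordering): the ring fusion is equilibrated at the saturated 6-ketone, before the C7=C8 bond exists, because in the 7-en-6-one the C9 hydrogen is γ to the ketone and α to the ester and base would endanger C9.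

Step 1
Reactants: 1 (S)-pantolactone
Product: 2 (2S)-2,4-dihydroxy-N-methoxy-N,3,3-trimethylbutanamide
Conditions: MeNH(OMe)·HCl, i-PrMgCl, THF, −20 → 0 °C
Reagents that add atoms: N,O-dimethylhydroxylamine hydrochloride, CNOC.Cl
Why: Aminolysis of the lactone by the chloromagnesium amide (Weinreb amide formation) opens the ring and frees the C5 hydroxyl as a separate handle, while the magnesium alkoxide at C3 shields the adjacent hydrogen so that the stereocentre is kept.

Step 2
Reactants: 2 (2S)-2,4-dihydroxy-N-methoxy-N,3,3-trimethylbutanamide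
Product: 3 (2S)-2,4-bis(tert-butyldimethylsilyloxy)-N-methoxy-N,3,3-trimethylbutanamide
Conditions: TBSOTf, 2,6-lutidine, CH2Cl2, −78 → 0 °C
Reagents that add atoms: tert-butyldimethylsilyl triflate, CC(C)(C)[Si](C)(C)OS(=O)(=O)C(F)(F)F
Why: O-Silylation with the silyl triflate and a hindered pyridine base caps both the primary and the hindered secondary hydroxyl and removes the risk of relactonisation.

Step 3
Reactants: 3 (2S)-2,4-bis(tert-butyldimethylsilyloxy)-N-methoxy-N,3,3-trimethylbutanamide; 4 3-chloro-2-methylprop-1-ene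
Product: 6 (5S)-5,7-bis(tert-butyldimethylsilyloxy)-2,6,6-trimethylhept-1-en-4-one, via 2-methylallylmagnesium chloride 5 (not isolated)
Conditions: 4, Mg, THF, 0 °C; then 3, −78 → −20 °C; aq. NH4Cl
Reagents that add atoms: none
Why: Grignard addition to the Weinreb amide stops at the chelated tetrahedral intermediate, so work-up should give the ketone without over-addition, and the cold, near-neutral quench keeps the alkene out of conjugation.

Step 4
Reactants: 6 (5S)-5,7-bis(tert-butyldimethylsilyloxy)-2,6,6-trimethylhept-1-en-4-one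
Product: 7 2-[(1S)-1,3-bis(tert-butyldimethylsilyloxy)-2,2-dimethylpropyl]-2-(2-methylallyl)-1,3-dioxolane
Conditions: (Me3SiOCH2)2, TMSOTf (cat.), CH2Cl2, −78 → −20 °C; pyridine quench
Reagents that add atoms: 1,2-bis(trimethylsilyloxy)ethane, C[Si](C)(C)OCCO[Si](C)(C)C
Why: Noyori ketalisation is aprotic and runs at low temperature, which should spare the silyl ethers, the C3 centre next to the carbonyl and the β,γ-position of the alkene.

Step 5
Reactants: 7 2-[(1S)-1,3-bis(tert-butyldimethylsilyloxy)-2,2-dimethylpropyl]-2-(2-methylallyl)-1,3-dioxolane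
Product: 8 1-{2-[(1S)-1,3-bis(tert-butyldimethylsilyloxy)-2,2-dimethylpropyl]-1,3-dioxolan-2-yl}propan-2-one
Conditions: O3, CH2Cl2/MeOH, −78 °C; then PPh3
Reagents that add atoms: ozone, [O-][O+]=O
Why: Ozonolysis with reductive work-up cleaves the only alkene to the methyl ketone (C10 with its methyl C20), while ketal and silyl ethers are inert.

Step 6
Reactants: 8 1-{2-[(1S)-1,3-bis(tert-butyldimethylsilyloxy)-2,2-dimethylpropyl]-1,3-dioxolan-2-yl}propan-2-one; 9 trimethyl phosphonoacetate
Product: 11 methyl (2E)-4-{2-[(1S)-1,3-bis(tert-butyldimethylsilyloxy)-2,2-dimethylpropyl]-1,3-dioxolan-2-yl}-3-methylbut-2-enoate, via sodium phosphonoacetate enolate 10 (not isolated)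
Conditions: 9, NaH, THF, 0 °C; then 8, 0 °C → reflux
Reagents that add atoms: none
Why: Horner–Wadsworth–Emmons olefination of the methyl ketone should favour the E enoate, in which the ester is trans to the branched C1 substituent and cis to the methyl group; the minor Z isomer is to be removed by chromatography.

Step 7
Reactants: 11 methyl (2E)-4-{2-[(1S)-1,3-bis(tert-butyldimethylsilyloxy)-2,2-dimethylpropyl]-1,3-dioxolan-2-yl}-3-methylbut-2-enoate
Product: 12 methyl (2E)-4-{2-[(1S)-1-(tert-butyldimethylsilyloxy)-3-hydroxy-2,2-dimethylpropyl]-1,3-dioxolan-2-yl}-3-methylbut-2-enoate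
Conditions: HF·pyridine, pyridine, THF, 0 °C → rt
Reagents that add atoms: none
Why: Selective desilylation is expected because the primary silyl ether is cleaved much faster than the C3 silyl ether, which is shielded by two fully substituted neighbours.

Step 8
Reactants: 12 methyl (2E)-4-{2-[(1S)-1-(tert-butyldimethylsilyloxy)-3-hydroxy-2,2-dimethylpropyl]-1,3-dioxolan-2-yl}-3-methylbut-2-enoate
Product: 13 methyl (2E)-4-{2-[(1S)-1-(tert-butyldimethylsilyloxy)-2,2-dimethyl-3-oxopropyl]-1,3-dioxolan-2-yl}-3-methylbut-2-enoate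
Conditions: Dess–Martin periodinane, pyridine, CH2Cl2, rt
Reagents that add atoms: none
Why: Dess–Martin oxidation under buffered conditions gives the non-enolisable C5 aldehyde without disturbing ketal, silyl ether or enoate.

Step 9
Reactants: 13 methyl (2E)-4-{2-[(1S)-1-(tert-butyldimethylsilyloxy)-2,2-dimethyl-3-oxopropyl]-1,3-dioxolan-2-yl}-3-methylbut-2-enoate
Product: 15 methyl (2E)-4-{2-[(1S)-1-(tert-butyldimethylsilyloxy)-2,2-dimethyl-4-oxobutyl]-1,3-dioxolan-2-yl}-3-methylbut-2-enoate, via methyl enol ether 14 (not isolated)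
Conditions: Ph3P(CH2OMe)Cl, KOt-Bu, THF, 0 °C; then HCl (1 M aq.), THF, 0 °C
Reagents that add atoms: (methoxymethyl)triphenylphosphonium chloride, COC[P+](c1ccccc1)(c1ccccc1)c1ccccc1.[Cl-]; water, O
Why: Wittig methoxymethylenation of the hindered aldehyde and mild acid hydrolysis of the enol ether add C6 as an aldehyde, the hindered α-silyloxy dioxolane being hydrolysed far more slowly than the enol ether.

Step 10
Reactants: 15 methyl (2E)-4-{2-[(1S)-1-(tert-butyldimethylsilyloxy)-2,2-dimethyl-4-oxobutyl]-1,3-dioxolan-2-yl}-3-methylbut-2-enoate; 16 (E)-1-bromoprop-1-ene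
Product: 18 methyl (2E)-4-{2-[(1S,5E)-1-(tert-butyldimethylsilyloxy)-4-hydroxy-2,2-dimethylhept-5-en-1-yl]-1,3-dioxolan-2-yl}-3-methylbut-2-enoate (both carbinol epimers), via (E)-prop-1-enyllithium 17 (not isolated)
Conditions: 16, t-BuLi (2 equiv), Et2O, −78 °C; then 15, −78 °C
Reagents that add atoms: none
Why: Bromine–lithium exchange proceeds with retention of the E geometry and the alkenyllithium adds to the aldehyde (1,2-addition) much faster than to the conjugated ester at −78 °C; the new carbinol centre is oxidised away in the next step.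

Step 11
Reactants: 18 methyl (2E)-4-{2-[(1S,5E)-1-(tert-butyldimethylsilyloxy)-4-hydroxy-2,2-dimethylhept-5-en-1-yl]-1,3-dioxolan-2-yl}-3-methylbut-2-enoate
Product: 19 methyl (2E)-4-{2-[(1S,5E)-1-(tert-butyldimethylsilyloxy)-2,2-dimethyl-4-oxohept-5-en-1-yl]-1,3-dioxolan-2-yl}-3-methylbut-2-enoate
Conditions: Dess–Martin periodinane, pyridine, CH2Cl2, rt
Reagents that add atoms: none
Why: Dess–Martin oxidation of the allylic alcohol gives the (E)-enone without isomerising either alkene.

Step 12
Reactants: 19 methyl (2E)-4-{2-[(1S,5E)-1-(tert-butyldimethylsilyloxy)-2,2-dimethyl-4-oxohept-5-en-1-yl]-1,3-dioxolan-2-yl}-3-methylbut-2-enoate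
Product: 20 methyl (2E)-4-{2-[(1S,3Z,5E)-1,4-bis(tert-butyldimethylsilyloxy)-2,2-dimethylhepta-3,5-dien-1-yl]-1,3-dioxolan-2-yl}-3-methylbut-2-enoate
Conditions: TBSOTf, Et3N, CH2Cl2, −78 → 0 °C
Reagents that add atoms: tert-butyldimethylsilyl triflate, CC(C)(C)[Si](C)(C)OS(=O)(=O)C(F)(F)F
Why: Soft enolisation (enol silylation) removes an α′-hydrogen at C5 to give the cross-conjugated 2-silyloxy diene, and the Z enol ether should form because the E isomer would press the quaternary C4 against the vinyl group.

Step 13
Reactants: 20 methyl (2E)-4-{2-[(1S,3Z,5E)-1,4-bis(tert-butyldimethylsilyloxy)-2,2-dimethylhepta-3,5-dien-1-yl]-1,3-dioxolan-2-yl}-3-methylbut-2-enoate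
Product: 21 Diels–Alder adduct: trans-fused decalin with C2 ethylene ketal, (3S)-OTBS, C6=C7 TBS enol ether, 8-methyl and 9-CO2Me (H5 anti to the C10 methyl; 3-O, 8-CH3 and 9-CO2Me cis to it)
Conditions: PhMe (0.01 M), BHT (cat.), 180 °C, sealed tube
Reagents that add atoms: none
Why: Heating folds the (E)-C9=C10 enoate over the s-cis C5=C6–C7=C8 silyloxy diene, and a concerted, asynchronous, suprafacial [4+2] cycloaddition forms C5–C10 and C8–C9; the closest known reaction type is the thermal intramolecular Diels–Alder reaction of 1,7,9-decatrienes that carry a 2-silyloxy diene and an enoate dienophile. Ring B is closed by the cycloaddition itself as a six-membered carbocycle from four diene and two dienophile carbons, and ring A is closed as the fused six-membered ring that the tether C1–C4 and the new C5–C10 bond complete. C9 and C10 are fixed relative to each other by the E geometry of the enoate (ester cis to the C10 methyl) and in the absolute sense by C3, whose silyloxy group sits equatorial in the chair-like tether between the fully substituted C2 and C4; C5 follows from the ester-endo, tether-exo transition state and C8 from the E-propenyl terminus. The step needs regiocontrol and π-facial selectivity: the first is secured by the tether and by the 6-silyloxy group, which makes C5 the nucleophilic terminus matched to the β-carbon C10, the second by the C3 substituent together with the Thorpe–Ingold bias of the C4 gem-dimethyl and C2 ketal groups. Incomplete endo/exo selectivity is tolerated because C5 is equilibrated in step 14 and C8 is erased in step 15, and the quaternary C4 and the E-propenyl group leave no hydrogen for a competing 1,5-shift in the diene.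

Step 14
Reactants: 21 Diels–Alder adduct
Product: 22 trans-fused 6-ketone (C7H2; 8-CH3 and 9-CO2Me cis to the C10 methyl; C2 ketal; 3-OTBS)
Conditions: NaOMe (cat.), MeOH/THF, 0 °C → rt
Reagents that add atoms: none
Why: Methanolysis of the enol silane frees the C6 ketone, and reversible enolisation toward C5 should equilibrate any cis-fused material to the more stable trans-fused decalin (thermodynamic epimerisation), while the alkyl silyl ether and the far less acidic C9 ester position stay intact.

Step 15
Reactants: 22 trans-fused 6-ketone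
Product: 24 7-en-6-one (C6 ketone; C7=C8 with 8-methyl; 9-CO2Me cis to the C10 methyl; trans-fused), via trimethylsilyl enol ether 23 (not isolated)
Conditions: LiN(i-Pr)2, TMSCl, THF, −78 °C; then Pd(OAc)2, MeCN, rt
Reagents that add atoms: none
Why: Kinetic deprotonation can occur only at C7, since C5 is tertiary and shielded, and Saegusa–Ito oxidation of the enol silane introduces the C7=C8 bond and removes the C8 stereocentre under neutral conditions that protect the now doubly activated C9 hydrogen.

Step 16
Reactants: 24 7-en-6-one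
Product: 25 allylic alcohol (6-OH axial and cis to the C10 methyl; C7=C8; 9-CO2Me)
Conditions: NaBH4, CeCl3·7H2O, MeOH, −78 → 0 °C
Reagents that add atoms: none
Why: Luche reduction gives 1,2-reduction of the enone without touching the ester, and hydride should enter from the face opposite the axial C10 and C4 methyl groups, which places the hydroxyl cis to the C10 methyl.

Step 17
Reactants: 25 allylic alcohol
Product: 26 allylic methyl carbonate (6-OCO2Me; otherwise as 25)
Conditions: LiN(SiMe3)2, ClCO2Me, THF, −78 → 0 °C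
Reagents that add atoms: methyl chloroformate, COC(=O)Cl
Why: Acylation of the preformed lithium alkoxide overcomes the hindrance of the axial alcohol and installs a leaving group that ionises irreversibly with zerovalent palladium.

Step 18
Reactants: 26 allylic methyl carbonate
Product: 27 homoallylic alcohol (C6H2; C7=C8; 9-CH2OH cis to the C10 methyl; C2 ketal; 3-OTBS)
Conditions: Pd(PPh3)4 (cat.), LiBHEt3 (slow addition, excess), THF, 0 °C → rt
Reagents that add atoms: none
Why: Zerovalent palladium ionises the axial carbonate from the open opposite face and hydride is delivered to the less substituted terminus C6 of the π-allyl complex (Tsuji–Trost-type allylic hydrogenolysis with a borohydride), which keeps the trisubstituted C7=C8 alkene, and the same hydride reduces the methyl ester to the C11 alcohol.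

Step 19
Reactants: 27 homoallylic alcohol
Product: 28 C11 aldehyde (9-CHO cis to the C10 methyl; C7=C8)
Conditions: Dess–Martin periodinane, pyridine, CH2Cl2, 0 °C
Reagents that add atoms: none
Why: Dess–Martin oxidation at 0 °C is mild enough that the β,γ-unsaturated aldehyde should neither epimerise at C9 nor move its alkene into conjugation.

Step 20
Reactants: 28 C11 aldehyde
Product: 29 9-vinyl compound (C11=C12; C7=C8; C2 ketal; 3-OTBS)
Conditions: Ph3PCH3Br, KN(SiMe3)2, THF, −78 → 0 °C
Reagents that add atoms: methyltriphenylphosphonium bromide, C[P+](c1ccccc1)(c1ccccc1)c1ccccc1.[Br-]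
Why: Wittig methylenation at low temperature is faster than enolisation of the hindered aldehyde, so C9 should keep its configuration.

Step 21
Reactants: 30 methyl acetoacetate
Product: 31 methyl (2E)-3-(trifluoromethylsulfonyloxy)but-2-enoate
Conditions: Tf2O, Me4NOH (aq.), hexanes, 5 °C → rt
Reagents that add atoms: triflic anhydride, O=S(=O)(OS(=O)(=O)C(F)(F)F)C(F)(F)F
Why: O-Triflation of the β-keto ester enolate with a non-chelating tetraalkylammonium counter-ion should give the E enol triflate, with the triflate trans to the ester, which is the geometry the side chain needs.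

Step 22
Reactants: 29 9-vinyl compound; 31 methyl (2E)-3-(trifluoromethylsulfonyloxy)but-2-enoate
Product: 33 methyl (13E)-enoate (C15 methyl ester of the full labda-7,13-diene skeleton; C2 ketal; 3-OTBS), via B-alkyl-9-BBN 32 (not isolated)
Conditions: 9-BBN-H, THF, rt; then 31, Pd(dppf)Cl2 (cat.), K3PO4 (aq.), DMF, rt → 40 °C
Reagents that add atoms: none
Why: 9-BBN hydroborates only the monosubstituted vinyl group, at its terminus C12, and B-alkyl Suzuki–Miyaura coupling with the enol triflate proceeds with retention of alkene geometry, which fixes the 13E configuration.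

Step 23
Reactants: 33 methyl (13E)-enoate
Product: 34 (13E)-allylic alcohol (C15-OH; C2 ketal; 3-OTBS)
Conditions: i-Bu2AlH, CH2Cl2, −78 °C
Reagents that add atoms: none
Why: Hydride reduction of the conjugated ester with i-Bu2AlH gives the allylic alcohol in the 1,2-sense without affecting ketal, silyl ether or alkenes.

Step 24
Reactants: 34 (13E)-allylic alcohol
Product: 35 C15 acetate (C2 ketal; 3-OTBS)
Conditions: Ac2O, pyridine, DMAP (cat.), CH2Cl2, 0 °C → rt
Reagents that add atoms: acetic anhydride, CC(=O)OC(C)=O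
Why: O-Acetylation of the primary allylic alcohol is unambiguous because it is the only free hydroxyl in the molecule.

Step 25
Reactants: 35 C15 acetate
Product: 36 (13E)-(3S,5S,9R,10S)-3-hydroxy-2-oxolabda-7,13-dien-15-yl acetate (target)
Conditions: HF (48% aq.), MeCN, 0 °C → rt
Reagents that add atoms: water, O
Why: Aqueous HF cleaves the last silyl ether and hydrolyses the dioxolane (global acidic deprotection), whose opening relieves the syn-axial contact with the C4 and C10 methyl groups, at an acidity the primary allylic acetate and the trisubstituted alkenes should tolerate; no stereocentre is touched.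

Compound list
1 | (S)-pantolactone, (3S)-3-hydroxy-4,4-dimethyloxolan-2-one | CC1(C)COC(=O)[C@H]1O | starting material
2 | (2S)-2,4-dihydroxy-N-methoxy-N,3,3-trimethylbutanamide | OCC(C)(C)[C@H](O)C(=O)N(C)OC | intermediate
3 | (2S)-2,4-bis(tert-butyldimethylsilyloxy)-N-methoxy-N,3,3-trimethylbutanamide | CC(C)(C)[Si](C)(C)OCC(C)(C)[C@H](O[Si](C)(C)C(C)(C)C)C(=O)N(C)OC | intermediate
4 | 3-chloro-2-methylprop-1-ene | CC(=C)CCl | starting material
5 | 2-methylallylmagnesium chloride | CC(=C)C[Mg]Cl | intermediate
6 | (5S)-5,7-bis(tert-butyldimethylsilyloxy)-2,6,6-trimethylhept-1-en-4-one | CC(C)(C)[Si](C)(C)OCC(C)(C)[C@H](O[Si](C)(C)C(C)(C)C)C(=O)CC(C)=C | intermediate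
7 | 2-[(1S)-1,3-bis(tert-butyldimethylsilyloxy)-2,2-dimethylpropyl]-2-(2-methylallyl)-1,3-dioxolane | CC(C)(C)[Si](C)(C)OCC(C)(C)[C@H](O[Si](C)(C)C(C)(C)C)C1(OCCO1)CC(C)=C | intermediate
8 | 1-{2-[(1S)-1,3-bis(tert-butyldimethylsilyloxy)-2,2-dimethylpropyl]-1,3-dioxolan-2-yl}propan-2-one | CC(C)(C)[Si](C)(C)OCC(C)(C)[C@H](O[Si](C)(C)C(C)(C)C)C1(OCCO1)CC(C)=O | intermediate
9 | trimethyl phosphonoacetate | COC(=O)CP(=O)(OC)OC | starting material
10 | sodium enolate of trimethyl phosphonoacetate | [Na+].COC(=O)[CH-]P(=O)(OC)OC | intermediate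
11 | methyl (2E)-4-{2-[(1S)-1,3-bis(tert-butyldimethylsilyloxy)-2,2-dimethylpropyl]-1,3-dioxolan-2-yl}-3-methylbut-2-enoate | CC(C)(C)[Si](C)(C)OCC(C)(C)[C@H](O[Si](C)(C)C(C)(C)C)C1(OCCO1)C/C(C)=C/C(=O)OC | intermediate
12 | methyl (2E)-4-{2-[(1S)-1-(tert-butyldimethylsilyloxy)-3-hydroxy-2,2-dimethylpropyl]-1,3-dioxolan-2-yl}-3-methylbut-2-enoate | OCC(C)(C)[C@H](O[Si](C)(C)C(C)(C)C)C1(OCCO1)C/C(C)=C/C(=O)OC | intermediate
13 | methyl (2E)-4-{2-[(1S)-1-(tert-butyldimethylsilyloxy)-2,2-dimethyl-3-oxopropyl]-1,3-dioxolan-2-yl}-3-methylbut-2-enoate | O=CC(C)(C)[C@H](O[Si](C)(C)C(C)(C)C)C1(OCCO1)C/C(C)=C/C(=O)OC | intermediate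
14 | methyl enol ether of the homologated aldehyde (C5=C6-OMe, E/Z mixture) | COC=CC(C)(C)[C@H](O[Si](C)(C)C(C)(C)C)C1(OCCO1)C/C(C)=C/C(=O)OC | intermediate
15 | methyl (2E)-4-{2-[(1S)-1-(tert-butyldimethylsilyloxy)-2,2-dimethyl-4-oxobutyl]-1,3-dioxolan-2-yl}-3-methylbut-2-enoate | O=CCC(C)(C)[C@H](O[Si](C)(C)C(C)(C)C)C1(OCCO1)C/C(C)=C/C(=O)OC | intermediate
16 | (E)-1-bromoprop-1-ene | C/C=C/Br | starting material
17 | (E)-prop-1-enyllithium | C/C=C/[Li] | intermediate
18 | methyl (2E)-4-{2-[(1S,5E)-1-(tert-butyldimethylsilyloxy)-4-hydroxy-2,2-dimethylhept-5-en-1-yl]-1,3-dioxolan-2-yl}-3-methylbut-2-enoate, both carbinol epimers | C/C=C/C(O)CC(C)(C)[C@H](O[Si](C)(C)C(C)(C)C)C1(OCCO1)C/C(C)=C/C(=O)OC | intermediate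
19 | methyl (2E)-4-{2-[(1S,5E)-1-(tert-butyldimethylsilyloxy)-2,2-dimethyl-4-oxohept-5-en-1-yl]-1,3-dioxolan-2-yl}-3-methylbut-2-enoate | C/C=C/C(=O)CC(C)(C)[C@H](O[Si](C)(C)C(C)(C)C)C1(OCCO1)C/C(C)=C/C(=O)OC | intermediate
20 | methyl (2E)-4-{2-[(1S,3Z,5E)-1,4-bis(tert-butyldimethylsilyloxy)-2,2-dimethylhepta-3,5-dien-1-yl]-1,3-dioxolan-2-yl}-3-methylbut-2-enoate (cycloaddition precursor) | C/C=C/C(O[Si](C)(C)C(C)(C)C)=C/C(C)(C)[C@H](O[Si](C)(C)C(C)(C)C)C1(OCCO1)C/C(C)=C/C(=O)OC | intermediate
21 | Diels–Alder adduct: trans-fused decalin, C2 ethylene ketal, (3S)-OTBS, C6=C7 TBS enol ether, 8-methyl, 9-CO2Me; H5 anti to the C10 methyl; 3-O, 8-CH3 and 9-CO2Me cis to it | COC(=O)[C@@H]1[C@H](C)C=C(O[Si](C)(C)C(C)(C)C)[C@@H]2C(C)(C)[C@H](O[Si](C)(C)C(C)(C)C)C3(OCCO3)C[C@@]12C | intermediate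
22 | trans-fused 6-ketone of 21 (C7H2) | COC(=O)[C@@H]1[C@H](C)CC(=O)[C@@H]2C(C)(C)[C@H](O[Si](C)(C)C(C)(C)C)C3(OCCO3)C[C@@]12C | intermediate
23 | C6=C7 trimethylsilyl enol ether of 22 | COC(=O)[C@@H]1[C@H](C)C=C(O[Si](C)(C)C)[C@@H]2C(C)(C)[C@H](O[Si](C)(C)C(C)(C)C)C3(OCCO3)C[C@@]12C | intermediate
24 | 7-en-6-one: C6 ketone, C7=C8, 9-CO2Me cis to the C10 methyl, trans-fused | COC(=O)[C@@H]1C(C)=CC(=O)[C@@H]2C(C)(C)[C@H](O[Si](C)(C)C(C)(C)C)C3(OCCO3)C[C@@]12C | intermediate
25 | allylic alcohol: 6-OH cis to the C10 methyl, C7=C8, 9-CO2Me | COC(=O)[C@@H]1C(C)=C[C@H](O)[C@@H]2C(C)(C)[C@H](O[Si](C)(C)C(C)(C)C)C3(OCCO3)C[C@@]12C | intermediate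
26 | 6-O-methoxycarbonyl derivative (methyl carbonate) of 25 | COC(=O)[C@@H]1C(C)=C[C@H](OC(=O)OC)[C@@H]2C(C)(C)[C@H](O[Si](C)(C)C(C)(C)C)C3(OCCO3)C[C@@]12C | intermediate
27 | homoallylic alcohol: C6H2, C7=C8, 9-CH2OH cis to the C10 methyl, C2 ketal, 3-OTBS | OC[C@@H]1C(C)=CC[C@@H]2C(C)(C)[C@H](O[Si](C)(C)C(C)(C)C)C3(OCCO3)C[C@@]12C | intermediate
28 | C11 aldehyde of 27 | O=C[C@@H]1C(C)=CC[C@@H]2C(C)(C)[C@H](O[Si](C)(C)C(C)(C)C)C3(OCCO3)C[C@@]12C | intermediate
29 | 9-vinyl compound (C11=C12) | C=C[C@@H]1C(C)=CC[C@@H]2C(C)(C)[C@H](O[Si](C)(C)C(C)(C)C)C3(OCCO3)C[C@@]12C | intermediate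
30 | methyl acetoacetate | COC(=O)CC(C)=O | starting material
31 | methyl (2E)-3-(trifluoromethylsulfonyloxy)but-2-enoate | C/C(OS(=O)(=O)C(F)(F)F)=C\C(=O)OC | intermediate
32 | B-alkyl-9-BBN: 29 carrying 9-borabicyclo[3.3.1]nonan-9-yl at C12 | C(C[C@@H]1C(C)=CC[C@@H]2C(C)(C)[C@H](O[Si](C)(C)C(C)(C)C)C3(OCCO3)C[C@@]12C)B4C5CCCC4CCC5 | intermediate
33 | methyl (13E)-labda-7,13-dien-15-oate with C2 ethylene ketal and (3S)-OTBS | COC(=O)/C=C(\C)CC[C@@H]1C(C)=CC[C@@H]2C(C)(C)[C@H](O[Si](C)(C)C(C)(C)C)C3(OCCO3)C[C@@]12C | intermediate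
34 | (13E)-labda-7,13-dien-15-ol with C2 ethylene ketal and (3S)-OTBS | OC/C=C(\C)CC[C@@H]1C(C)=CC[C@@H]2C(C)(C)[C@H](O[Si](C)(C)C(C)(C)C)C3(OCCO3)C[C@@]12C | intermediate
35 | C15 acetate of 34 | CC(=O)OC/C=C(\C)CC[C@@H]1C(C)=CC[C@@H]2C(C)(C)[C@H](O[Si](C)(C)C(C)(C)C)C3(OCCO3)C[C@@]12C | intermediate
36 | (13E)-(3S,5S,9R,10S)-3-hydroxy-2-oxolabda-7,13-dien-15-yl acetate (CNP0164008.1) | CC(=O)OC/C=C(\C)CC[C@@H]1C(C)=CC[C@@H]2C(C)(C)[C@H](O)C(=O)C[C@@]12C | target

Total step count: 25. Longest linear sequence: 24 steps (steps 1–20 and 22–25); step 21 is a one-step side branch.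

Steps most likely to fail

Step 13. The β,β-disubstituted enoate must form the quaternary C10 beside the C4 gem-dimethyl carbon, so the cycloaddition may need a temperature at which the silyl dienol ether degrades, or the C3 substituent may discriminate the two π-faces too weakly. The fallback sets out from enone 19 and closes both rings stepwise by an intramolecular double Michael reaction, a known annulation of enone–enoate substrates. With LiN(SiMe3)2 in THF at −78 → 0 °C the C5 enolate of 19 would add to C10 and the resulting ester enolate would add to C8. Each bond then forms in a separate polar step and no compressed concerted transition state is required. The sequence would deliver keto ester 22 after equilibration under the conditions of step 14 and rejoins the route there; no new compound arises (F0).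

Step 18. Hydride may be delivered to C8 instead of C6, the π-allyl complex may lose a β-hydrogen to give a diene, or hydride may attack the carbonate carbonyl and merely return the alcohol. The fallback sets out from allylic alcohol 25 and removes the oxygen by a radical chain (Barton–McCombie deoxygenation). NaH, CS2 and MeI in THF would give the S-methyl xanthate F1. Bu3SnH and AIBN in toluene at 80 °C would generate the C6–C7–C8 allyl radical, which should take hydrogen at the less hindered C6 terminus to give the 6-deoxy methyl ester F2. LiAlH4 in THF at 0 °C would then reduce the ester and rejoin the route at alcohol 27.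

Step 4. Ketalisation of the hindered α-silyloxy ketone may be slow, and under forcing the β,γ-alkene may migrate into conjugation or a silyl group may be lost. The fallback sets out from Weinreb amide 3 and builds the dioxolane by conjugate addition instead of carbonyl exchange. i-Bu2AlH in THF at −78 °C would give the aldehyde F3. The Ohira–Bestmann reagent with K2CO3 in MeOH at 0 °C would give the terminal alkyne F4. n-BuLi followed by N-methoxy-N-methylacetamide would give the ynone F5. Ethylene glycol with catalytic NaH in THF would then add twice to the ynone (double oxa-Michael addition, the second addition intramolecular) and give the β-keto dioxolane, which is methyl ketone 8; the route is rejoined there and steps 3–5 are bypassed.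

Further compounds
F0 | step 13 | none | none
F1 | step 18 | S-methyl xanthate of 25 (6-OC(=S)SMe) | COC(=O)[C@@H]1C(C)=C[C@H](OC(=S)SC)[C@@H]2C(C)(C)[C@H](O[Si](C)(C)C(C)(C)C)C3(OCCO3)C[C@@]12C
F2 | step 18 | 6-deoxy methyl ester (C6H2, C7=C8, 9-CO2Me, C2 ketal, 3-OTBS) | COC(=O)[C@@H]1C(C)=CC[C@@H]2C(C)(C)[C@H](O[Si](C)(C)C(C)(C)C)C3(OCCO3)C[C@@]12C
F3 | step 4 | (2S)-2,4-bis(tert-butyldimethylsilyloxy)-3,3-dimethylbutanal | CC(C)(C)[Si](C)(C)OCC(C)(C)[C@H](O[Si](C)(C)C(C)(C)C)C=O
F4 | step 4 | (3R)-3,5-bis(tert-butyldimethylsilyloxy)-4,4-dimethylpent-1-yne (same spatial arrangement as in 3) | CC(C)(C)[Si](C)(C)OCC(C)(C)[C@H](O[Si](C)(C)C(C)(C)C)C#C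
F5 | step 4 | (5R)-5,7-bis(tert-butyldimethylsilyloxy)-6,6-dimethylhept-3-yn-2-one | CC(C)(C)[Si](C)(C)OCC(C)(C)[C@H](O[Si](C)(C)C(C)(C)C)C#CC(C)=O
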